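**Remarks on the chemistry**

- Assumption: porcine pancreatic lipase is taken to acylate (S)-lavandulol faster than (R)-lavandulol, so the R alcohol is the one recovered. If the preference were the reverse, the R enantiomer would be taken from the hemisuccinate by saponification, with no other change.
- "Lavandulyl" means the 5-methyl-2-(prop-1-en-2-yl)hex-4-en-1-yl group in the configuration of the target. It is S whenever its CH2 is bound to carbon and corresponds in space to R in alcohol 2 and iodide 3, because CH2–O and CH2–I outrank the isopropenyl carbon and CH2–C does not.
- MOM is methoxymethyl. Locants C2–C8a and O1 are those of the chromenone 20. "Chain C1–C8" are those of octadienoate 11, with chain C1 = C8a, C2 = C8, C3 = C7, C4 = C6, C5 = C5, C6 = C4a, C7 = C4, C8 = C3.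
- Compound numbers are those of the list after the steps.

## Analysis of the target

The target 20 is a flavonol: benzene ring A is fused to 4-pyranone ring C, ring B (2,4-dihydroxyphenyl) sits on C2, hydroxyls are on C3, C5 and C7, and a lavandulyl chain is on C8. The only stereocentre is C2 of that chain (S); it is two bonds from ring A and has no stereochemical partner, so it is best brought in ready-made from (R)-lavandulol 2. The sensitive groups are the 1,1-disubstituted and trisubstituted alkenes of the chain, which rule out hydrogenolysis, electrophilic oxidants and strong Brønsted or Lewis acids, since acid could add the C7 hydroxyl across the isopropenyl group or move that double bond onto the stereocentre. The electron-rich phenols and the 3-hydroxypyranone are in addition air-sensitive under base. The main difficulty is regiochemical: ring A carries five substituents, and the chain must be on C8 and not on C6. These two positions differ only in which ortho oxygen, O8a or O5, becomes the ring oxygen, so direct alkylation of a phloroglucinol or closure of a 2,6-dihydroxyaryl ketone would give both isomers. The strategy rests on the polyketide pattern of ring A: going round C8a, C8, C7, C6, C5 and C4a the substituents are O, alkyl, O, H, O and acyl, which is a 2-alkyl-3,5,7-trioxooctanoate folded so that C4a meets the ester carbon C8a, with C4 as the ketone. Closing that bond makes O8a, the former ester oxygen, the one ring A oxygen that differs from O5 and O7.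

## Retrosynthetic reasoning

**20 from 19.** The five O–CH2 acetal bonds are cut. One acetal type on all five oxygens allows a single final deprotection that is neither reductive nor oxidative. The forward step must cleave aryl and enol acetals faster than it protonates the isopropenyl group.

**19 from 18.** The O1–C2 bond of ring C is cut, giving the 2-hydroxyaryl 1,3-diketone 18. In 18 the only free phenol is O8a, so dehydration can close only on the side of C8. The C8-versus-C6 question is therefore settled by structure. The forward step needs a buffered acid that leaves the O5 acetal in place until the ring is closed.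

**18 from 17, and 17 from 13 and 16.** The C2–C3 bond is cut as an O-to-C aroyl shift (Baker–Venkataraman), and the aryl ester 17 is cut at its acyl–oxygen bond into phenol 13 and acid 16. C3 already carries its oxygen in 13, so no oxidation of a flavone is needed later. Acid 16 is coupled directly under carbodiimide activation, because activation that generates chloride and acid next to the ortho acetal oxygen would put that acetal at risk. Acid 16 goes back through its MOM ester 15 to 14.

**13 from 11, via 12.** The C4a–C8a bond is cut; this is the strategic disconnection. It opens ring A to the keto dienoate 11, in which O5 and O7 are enol ethers and C8a is an ester carbon. The forward closure is an intramolecular Claisen condensation. It fixes the position of the side chain relative to the acyl group and delivers O8a as the only free hydroxyl. One C–C bond and one ring are made, and no stereocentre.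

**11 from 7 and 10.** The C4a–C4 bond is cut. The two-carbon unit C4–C3 with its oxygen comes from amide 10, and the terminal methyl of dienoate 7 is the nucleophile. The N-methoxy-N-methyl amide 10 is chosen so that the ketone stays masked as a chelate until quench and 11 is not exposed to base before the key step. Amide 10 goes back through 9 to 8.

**7 from 6.** The two enol O–CH2 bonds are cut, giving the 3,5-dioxo ester 6. The same acetal that protects the phenols later is used here to fix the folding pattern of the chain.

**6 from 5.** The C6–C5 bond is cut (chain C4–C5). An acetyl unit, which supplies C5 and C4a, is added to the γ-carbon of the dianion of β-keto ester 5.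

**5 from 4 and 3.** The bond between C8 and the side-chain CH2 is cut. Compound 4 supplies C8a, C8, C7 and C6, and its doubly activated carbon is alkylated by iodide 3. The stereocentre is one carbon away from the reacting centre and has no acidic hydrogen, so it is not at risk. The bond is made on an enolate and not on an arene, which is the reliable way to attach a β-branched alkyl group.

**3 from 2 from 1.** Iodide 3 comes from alcohol 2 by substitution at the primary carbon, and 2 from racemic 1 by enzymatic resolution. This is the one point where absolute configuration is set.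

## Alternatives that were turned down

Alternative 1: carbon monoxide as the source of C4 in a carbonylative three-component coupling.
- Disconnection: C4a–C4 and C4–C3. C4 is traced back to carbon monoxide A4, ring A to an aryl iodide A2, and C3 with ring B to a ketone A3.
- Forward key step: oxidative addition of 2-iodo-4-lavandulyl-1-methoxy-3,5-bis(methoxymethoxy)benzene A2 to zerovalent palladium and insertion of A4 would be followed by capture of the acyl–palladium bond by the magnesium enolate of 2-(methoxymethoxy)-1-[2,4-bis(triisopropylsiloxy)phenyl]ethanone A3. The product would be the open-chain diketone 1-[3-lavandulyl-6-methoxy-2,4-bis(methoxymethoxy)phenyl]-2-(methoxymethoxy)-3-[2,4-bis(triisopropylsiloxy)phenyl]propane-1,3-dione A1; no ring closes in this step.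
- For: two skeletal bonds form at once, and A3 delivers ring B with C2 and C3 in one piece. The iodine of A2 can be introduced without a regiochemical question, because before iodination the two unsubstituted ring positions are equivalent. On convergence and probably on longest linear sequence this plan is stronger than the chosen route.
- Against: the iodine of A2 sits between two alkoxy groups on an electron-rich ring, so oxidative addition is demanding. The enolate of A3 is a secondary, oxygen-bearing carbon nucleophile, so its capture of a crowded acylpalladium centre is demanding as well. Direct arylation without uptake of A4, O-acylation of the enolate, and sequestration of base by the more acidic product A1 compete. To keep O5 from competing with O8a in the later ring closure, O5 must be a methyl ether, and its removal needs a strongly Lewis acidic demethylation in the presence of the lavandulyl alkenes and a free C7 hydroxyl. Three kinds of protecting group need three removals. A2 itself requires the lavandulyl group to be joined to a metalated arene, a poor reaction for a β-branched primary iodide such as 3.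
- Comparison: the chosen strategy makes only one bond in its key step, but it obtains the O8a/O5 distinction for nothing and ends with one mild deprotection.

Alternative 2: ring A built last by ketene benzannulation.
- Disconnection: C5–C6, C7–C8 and C4a–C5; ring A is removed entirely from a complete ring B–ring C unit.
- Forward key step: the diazo ketone 2-[2,4-bis(methoxymethoxy)phenyl]-6-[(4S)-2-diazo-7-methyl-4-(prop-1-en-2-yl)oct-6-enoyl]-3-(methoxymethoxy)-4H-pyran-4-one A6 would undergo Wolff rearrangement to the ketene (4S)-2-{6-[2,4-bis(methoxymethoxy)phenyl]-5-(methoxymethoxy)-4-oxo-4H-pyran-2-yl}-7-methyl-4-(prop-1-en-2-yl)octa-1,6-dien-1-one A7, which carries the pyranone and the lavandulyl group on the same carbon. [2+2] addition of (triisopropylsiloxy)ethyne A8 to A7, four-electron ring opening and six-electron ring closure would give 5-hydroxy-8-lavandulyl-3-(methoxymethoxy)-2-[2,4-bis(methoxymethoxy)phenyl]-7-(triisopropylsiloxy)-4H-chromen-4-one A5.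
- For: three C–C bonds form in one operation, and the pericyclic sequence dictates the position of every ring A substituent. Ring C exists beforehand, so no closure regiochemistry arises. Only deprotection follows A5, so this plan is clearly stronger than the chosen route after the key step.
- Against: A7 carries two alkenes in its own side chain. The prenyl double bond is reached through a three-atom tether from the substituted ketene carbon, the classic arrangement for intramolecular ketene–alkene [2+2] addition, which would compete with intermolecular capture by A8. A6 requires a 2-aryl-3-oxy-4-pyranone acylated on C8a, followed by diazo transfer to a carbon that already bears the lavandulyl group, a long linear prelude. The electrocyclic closure must use the pyranone C4a=C8a bond, and the ring opening needs heat in the presence of a 1,5-diene.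
- Comparison: the chosen strategy uses only enolate chemistry, in which the alkenes are spectators. Its risk is low reactivity of one ester, not chemoselectivity among several reactive π-systems.

Alternative 3: aryne annulation with an enolized β-keto ester.
- Disconnection: O1–C8a and C4–C4a.
- Forward key step: a fluoride source would convert 2-lavandulyl-3,5-bis(methoxymethoxy)-6-(trimethylsilyl)phenyl trifluoromethanesulfonate A10 into the aryne 3-lavandulyl-4,6-bis(methoxymethoxy)-1,2-didehydrobenzene A11. The enolate oxygen of methyl 2-(methoxymethoxy)-3-[2,4-bis(methoxymethoxy)phenyl]-3-oxopropanoate A12 would add to C8a of A11, and the resulting C4a anion would attack the ester of A12. The product is 8-lavandulyl-3,5,7-tris(methoxymethoxy)-2-[2,4-bis(methoxymethoxy)phenyl]-4H-chromen-4-one A9, and A9 is the same compound as 19.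
- For: this is the most convergent plan. The whole tricycle forms in one step from A10 and A12, and it reaches directly what the chosen route reaches only four steps after its key step. The C5 acetal oxygen also biases A11 correctly, since a nucleophile adds at the aryne carbon remote from an alkoxy group, which is C8a.
- Against: β-keto esters normally add to arynes through carbon, and the adduct then inserts the aryne into the C–C bond. The required O-arylation followed by C-acylation therefore runs against the innate selectivity of the ambident enolate of A12. C8a of A11 is also flanked by the lavandulyl group, so sterics oppose the electronic bias. The aryl anion must be acylated before the acidic keto ester A12 protonates it. A10 is a pentasubstituted benzene whose preparation needs the same lavandulylated phloroglucinol with one oxygen distinguished from the others, so the regiochemical problem is moved, not removed.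
- Comparison: the chosen strategy is longer after the key step, but each bond is made by a reaction of known type, and the one selectivity that matters is enforced by the structure of the precursor.

Key step: step 9

## Steps

Step 1
Reactants: 1 racemic lavandulol
Product: 2 (R)-lavandulol
Conditions: porcine pancreatic lipase, succinic anhydride (0.7 equiv), Et2O, 25 °C, run to about 60% conversion; hemisuccinate removed with aq. Na2CO3
Reagents that add atoms: none
Why: Lipase-catalysed kinetic resolution by enantioselective acylation; the S alcohol should be converted to the acid ester and washed out, and running past half conversion should raise the enantiomeric purity of the recovered R alcohol (a second pass is possible). The only stereocentre of the route is fixed here.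

Step 2
Reactants: 2 (R)-lavandulol
Product: 3 (R)-lavandulyl iodide
Conditions: PPh3, I2, imidazole, CH2Cl2, 0 → 25 °C, dark
Reagents that add atoms: iodine, II
Why: Appel-type iodination, an SN2 displacement of the oxyphosphonium group at the primary carbon; the stereocentre is adjacent to but not part of the reacting centre, and the alcohol is homoallylic, so no allylic transposition is possible.

Step 3
Reactants: 3 (R)-lavandulyl iodide; 4 methyl acetoacetate
Product: 5 methyl 2-lavandulylacetoacetate (both C2 epimers)
Conditions: 4 (1.6 equiv), NaH (1.5 equiv), THF–DMF, 0 °C; then 3, 55 °C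
Reagents that add atoms: none
Why: Acetoacetic ester alkylation, SN2 attack of a soft stabilised enolate on a primary iodide; β-branching slows the substitution, hence warm DMF, and the excess of 4 keeps the medium free of strong base so that elimination and dialkylation are suppressed. The new C2 centre is unselective and irrelevant because it becomes sp2 in step 5.

Step 4
Reactants: 5 methyl 2-lavandulylacetoacetate
Product: 6 methyl 2-lavandulyl-3,5-dioxohexanoate
Conditions: LiN(i-Pr)2 (2.3 equiv), THF, −78 → 0 °C; MeC(O)N(OMe)Me (1.2 equiv), −78 → 0 °C; aq. NH4Cl
Reagents that add atoms: N-methoxy-N-methylacetamide, CC(=O)N(C)OC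
Why: γ-Acylation of a β-keto ester dianion; the second deprotonation occurs at the methyl group and this more basic carbon attacks the amide. The chelated tetrahedral adduct of the Weinreb amide survives until quench, so the more acidic product cannot quench unreacted dianion.

Step 5
Reactants: 6 methyl 2-lavandulyl-3,5-dioxohexanoate
Product: 7 methyl 2-lavandulyl-3,5-bis(methoxymethoxy)hexa-2,4-dienoate (mixture of double-bond isomers)
Conditions: NaH (1.1 equiv), THF–DMPU (4:1), 0 °C, then MOMCl (1.1 equiv); NaH (1.3 equiv), then MOMCl (1.3 equiv), 0 → 25 °C
Reagents that add atoms: chloromethyl methyl ether, COCCl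
Why: O-Alkylation of 1,3-dicarbonyl enolates by a hard alkoxymethyl chloride in a dipolar medium; whichever oxygen reacts first, the second enolate (through chain C2–H) gives the same 3,5-dialkoxy dienoate, and C-alkylation at the tertiary chain C2 is sterically disfavoured. The double-bond geometry need not be controlled because it is erased in the anions of steps 8 and 9.

Step 6
Reactants: 8 methyl glycolate
Product: 9 methyl 2-(methoxymethoxy)acetate
Conditions: MOMCl, i-Pr2NEt, CH2Cl2, 0 → 25 °C
Reagents that add atoms: chloromethyl methyl ether, COCCl
Why: Standard MOM ether formation from a primary alcohol with an amine base; the ester is inert.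

Step 7
Reactants: 9 methyl 2-(methoxymethoxy)acetate
Product: 10 N-methoxy-2-(methoxymethoxy)-N-methylacetamide
Conditions: MeNH(OMe)·HCl (1.5 equiv), i-PrMgCl (3.0 equiv), THF, −20 → 0 °C; aq. NH4Cl
Reagents that add atoms: N,O-dimethylhydroxylamine hydrochloride, CNOC.Cl
Why: Direct conversion of an ester to a Weinreb amide by the amide ClMgN(OMe)Me made in the flask; the adduct is stable at low temperature, so no ketone or tertiary alcohol forms.

Step 8
Reactants: 7 methyl 2-lavandulyl-3,5-bis(methoxymethoxy)hexa-2,4-dienoate; 10 N-methoxy-2-(methoxymethoxy)-N-methylacetamide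
Product: 11 methyl (2E,4E)-2-lavandulyl-3,5,8-tris(methoxymethoxy)-7-oxoocta-2,4-dienoate (with its double-bond isomers)
Conditions: LiN(i-Pr)2 (1.2 equiv), THF, −78 °C; then 10 (1.3 equiv), −78 → −30 °C; aq. NH4Cl at −78 °C
Reagents that add atoms: none
Why: Deprotonation of the terminal methyl gives an extended lithium trienolate (a doubly vinylogous ester enolate, as in side-chain metalation of 4-alkoxy-6-methyl-2-pyranones), which is acylated at its remote carbon by the Weinreb amide. Attack there restores the push–pull dienoate, whereas the internal carbons are hindered (chain C2 is fully substituted); the chelated adduct releases the ketone only on quench, so 11 does not meet base before step 9.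

Step 9
Reactants: 11 methyl (2E,4E)-2-lavandulyl-3,5,8-tris(methoxymethoxy)-7-oxoocta-2,4-dienoate
Product: 13 1-[2-hydroxy-3-lavandulyl-4,6-bis(methoxymethoxy)phenyl]-2-(methoxymethoxy)ethanone, via cyclohexadienone tautomer 12 (not isolated)
Conditions: LiN(SiMe3)2 (2.5 equiv), THF, −78 → 25 °C (40 °C if closure is slow); aq. NH4Cl
Reagents that add atoms: none
Why: LiN(SiMe3)2 removes a proton from chain C6 (C4a), the only strongly acidic site, giving an enolate delocalised from the C4 oxygen through both enol ethers into the ester; in this anion the chain C2=C3 and C4=C5 bonds have reduced double-bond order, so the geometric isomers of 11 should interconvert and pass through the U-shaped form in which C4a lies over the ester carbon C8a. C4a then adds to the ester carbonyl in a 6-exo-trig closure of ring A, an intramolecular Claisen (Dieckmann-type) acyl substitution of the kind by which 3,5,7-triketo esters are known to give acylphloroglucinols, and loss of methoxide gives dienone 12, which is deprotonated at once to the aromatic phenoxide of 13, so the sequence is driven forward. No stereocentre is created (C4a is sp3 only in 12) and the side-chain centre has no acidic hydrogen and is untouched. The selectivity required is C–C bond formation in the Claisen sense with O8a as the only free phenol; it is secured because O5 and O7 are locked as enol ethers, which leaves the ester as the only carbonyl that C4a can reach and removes the oxygen nucleophile that would otherwise lactonise onto it, and because chain C2 (C8), the nucleophile of the aldol fold, is tied up as a fully substituted alkene carbon. The lithium counter-ion keeps the enolate oxygen in a tight ion pair and so favours attack through carbon over oxygen attack at chain C3. A hindered silylamide is used in place of an alkoxide, because an alkoxide could cleave the C4a–C4 bond by retro-Claisen attack on the ketone or exchange the acetal-type enol ethers by addition–elimination.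

Step 10
Reactants: 14 2,4-dihydroxybenzoic acid
Product: 15 methoxymethyl 2,4-bis(methoxymethoxy)benzoate
Conditions: NaH (3.5 equiv), MOMCl (3.5 equiv), DMF, 0 → 25 °C
Reagents that add atoms: chloromethyl methyl ether, COCCl
Why: Exhaustive alkylation of carboxylate and both phenoxides; full deprotonation with NaH overcomes the hydrogen bond that makes the ortho hydroxyl sluggish under amine bases.

Step 11
Reactants: 15 methoxymethyl 2,4-bis(methoxymethoxy)benzoate
Product: 16 2,4-bis(methoxymethoxy)benzoic acid
Conditions: LiOH (3 equiv), THF–MeOH–H2O, 25 °C; then 1 M HCl to pH 4 at 0 °C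
Reagents that add atoms: lithium hydroxide, [Li+].[OH-]
Why: Saponification of the acyloxymethyl ester by acyl–oxygen cleavage; aryl MOM ethers are stable to base, and the acidification is kept cold and mild so that they survive.

Step 12
Reactants: 13 1-[2-hydroxy-3-lavandulyl-4,6-bis(methoxymethoxy)phenyl]-2-(methoxymethoxy)ethanone; 16 2,4-bis(methoxymethoxy)benzoic acid
Product: 17 6-lavandulyl-2-[(methoxymethoxy)acetyl]-3,5-bis(methoxymethoxy)phenyl 2,4-bis(methoxymethoxy)benzoate
Conditions: i-PrN=C=N-i-Pr (1.5 equiv), DMAP (0.5 equiv), CH2Cl2, 0 → 25 °C
Reagents that add atoms: none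
Why: Steglich esterification; the acylpyridinium ion formed from the activated acid is reactive enough for a hindered, hydrogen-bonded phenol, and the neutral conditions avoid chloride-generating activation of the acid beside an ortho MOM ether.

Step 13
Reactants: 17 6-lavandulyl-2-[(methoxymethoxy)acetyl]-3,5-bis(methoxymethoxy)phenyl 2,4-bis(methoxymethoxy)benzoate
Product: 18 1-[2-hydroxy-3-lavandulyl-4,6-bis(methoxymethoxy)phenyl]-2-(methoxymethoxy)-3-[2,4-bis(methoxymethoxy)phenyl]propane-1,3-dione
Conditions: LiN(SiMe3)2 (3.0 equiv), THF, −78 → 0 °C; aq. NH4Cl
Reagents that add atoms: none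
Why: Baker–Venkataraman rearrangement; the enolate of the α-alkoxy ketone attacks the neighbouring aryl ester through a six-membered cyclic adduct that opens to the phenoxide of the 1,3-diketone, forming C2–C3. The carbon between the carbonyls is configurationally labile and is lost as a stereocentre in step 14.

Step 14
Reactants: 18 1-[2-hydroxy-3-lavandulyl-4,6-bis(methoxymethoxy)phenyl]-2-(methoxymethoxy)-3-[2,4-bis(methoxymethoxy)phenyl]propane-1,3-dione
Product: 19 8-lavandulyl-3,5,7-tris(methoxymethoxy)-2-[2,4-bis(methoxymethoxy)phenyl]-4H-chromen-4-one
Conditions: NaOAc, AcOH, 80 °C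
Reagents that add atoms: none
Why: Acid-catalysed cyclodehydration of a 2-hydroxyaryl 1,3-diketone; the only free phenol, O8a, adds to the ring B carbonyl and the hemiketal loses water, forming O1–C2. The acetate buffer is too weak to cleave the O5 acetal before the ring has closed, so the side chain ends on C8.

Step 15
Reactants: 19 8-lavandulyl-3,5,7-tris(methoxymethoxy)-2-[2,4-bis(methoxymethoxy)phenyl]-4H-chromen-4-one
Product: 20 2-(2,4-dihydroxyphenyl)-3,5,7-trihydroxy-8-lavandulyl-4H-chromen-4-one (target)
Conditions: 3 M aq. HCl–MeOH (1:10), THF as cosolvent, 40–45 °C, under Ar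
Reagents that add atoms: none
Why: Acid-catalysed transacetalisation of the five MOM ethers to methanol; protonation of an acetal oxygen is much easier than protonation of the isopropenyl group, so moderate acid strength and temperature should leave the side chain and its stereocentre intact.

## Compound list

1 | racemic lavandulol, (±)-5-methyl-2-(prop-1-en-2-yl)hex-4-en-1-ol | C=C(C)C(CO)CC=C(C)C | starting material
2 | (R)-lavandulol, (2R)-5-methyl-2-(prop-1-en-2-yl)hex-4-en-1-ol | C=C(C)[C@@H](CC=C(C)C)CO | intermediate
3 | (R)-lavandulyl iodide, (3R)-3-(iodomethyl)-2,6-dimethylhepta-1,5-diene | C=C(C)[C@@H](CC=C(C)C)CI | intermediate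
4 | methyl acetoacetate (methyl 3-oxobutanoate) | CC(=O)CC(=O)OC | starting material
5 | methyl (4S)-2-acetyl-7-methyl-4-(prop-1-en-2-yl)oct-6-enoate, both C2 epimers | C=C(C)[C@@H](CC=C(C)C)CC(C(C)=O)C(=O)OC | intermediate
6 | methyl 2-[(2S)-5-methyl-2-(prop-1-en-2-yl)hex-4-en-1-yl]-3,5-dioxohexanoate, C2 epimers and enol tautomers | C=C(C)[C@@H](CC=C(C)C)CC(C(=O)OC)C(=O)CC(C)=O | intermediate
7 | methyl 3,5-bis(methoxymethoxy)-2-[(2S)-5-methyl-2-(prop-1-en-2-yl)hex-4-en-1-yl]hexa-2,4-dienoate, mixture of double-bond isomers | C=C(C)[C@@H](CC=C(C)C)CC(C(=O)OC)=C(OCOC)C=C(C)OCOC | intermediate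
8 | methyl glycolate (methyl 2-hydroxyacetate) | COC(=O)CO | starting material
9 | methyl 2-(methoxymethoxy)acetate | COCOCC(=O)OC | intermediate
10 | N-methoxy-2-(methoxymethoxy)-N-methylacetamide | COCOCC(=O)N(C)OC | intermediate
11 | methyl (2E,4E)-3,5,8-tris(methoxymethoxy)-2-[(2S)-5-methyl-2-(prop-1-en-2-yl)hex-4-en-1-yl]-7-oxoocta-2,4-dienoate; the isomer that can close, accompanied by its double-bond isomers | C=C(C)[C@@H](CC=C(C)C)C/C(C(=O)OC)=C(OCOC)/C=C(OCOC)\CC(=O)COCOC | intermediate
12 | 6-[(methoxymethoxy)acetyl]-3,5-bis(methoxymethoxy)-2-[(2S)-5-methyl-2-(prop-1-en-2-yl)hex-4-en-1-yl]cyclohexa-2,4-dien-1-one, C6 unassigned | C=C(C)[C@@H](CC=C(C)C)CC1=C(OCOC)C=C(OCOC)C(C(=O)COCOC)C1=O | intermediate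
13 | 1-{2-hydroxy-4,6-bis(methoxymethoxy)-3-[(2S)-5-methyl-2-(prop-1-en-2-yl)hex-4-en-1-yl]phenyl}-2-(methoxymethoxy)ethan-1-one | C=C(C)[C@@H](CC=C(C)C)Cc1c(OCOC)cc(OCOC)c(C(=O)COCOC)c1O | intermediate
14 | 2,4-dihydroxybenzoic acid | O=C(O)c1ccc(O)cc1O | starting material
15 | methoxymethyl 2,4-bis(methoxymethoxy)benzoate | COCOC(=O)c1ccc(OCOC)cc1OCOC | intermediate
16 | 2,4-bis(methoxymethoxy)benzoic acid | COCOc1ccc(C(=O)O)c(OCOC)c1 | intermediate
17 | 2-[(methoxymethoxy)acetyl]-3,5-bis(methoxymethoxy)-6-[(2S)-5-methyl-2-(prop-1-en-2-yl)hex-4-en-1-yl]phenyl 2,4-bis(methoxymethoxy)benzoate | C=C(C)[C@@H](CC=C(C)C)Cc1c(OCOC)cc(OCOC)c(C(=O)COCOC)c1OC(=O)c1ccc(OCOC)cc1OCOC | intermediate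
18 | 1-{2-hydroxy-4,6-bis(methoxymethoxy)-3-[(2S)-5-methyl-2-(prop-1-en-2-yl)hex-4-en-1-yl]phenyl}-2-(methoxymethoxy)-3-[2,4-bis(methoxymethoxy)phenyl]propane-1,3-dione, C2 of the propanedione unassigned | C=C(C)[C@@H](CC=C(C)C)Cc1c(OCOC)cc(OCOC)c(C(=O)C(OCOC)C(=O)c2ccc(OCOC)cc2OCOC)c1O | intermediate
19 | 3,5,7-tris(methoxymethoxy)-2-[2,4-bis(methoxymethoxy)phenyl]-8-[(2S)-5-methyl-2-(prop-1-en-2-yl)hex-4-en-1-yl]-4H-chromen-4-one | C=C(C)[C@@H](CC=C(C)C)Cc1c(OCOC)cc(OCOC)c2c(=O)c(OCOC)c(-c3ccc(OCOC)cc3OCOC)oc12 | intermediate
20 | 2-(2,4-dihydroxyphenyl)-3,5,7-trihydroxy-8-[(2S)-5-methyl-2-(prop-1-en-2-yl)hex-4-en-1-yl]-4H-chromen-4-one | C=C(C)[C@@H](CC=C(C)C)Cc1c(O)cc(O)c2c(=O)c(O)c(-c3ccc(O)cc3O)oc12 | target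

## Step count and risk

Total step count: 15. Longest linear sequence: 11 (steps 1, 2, 3, 4, 5, 8, 9, 12, 13, 14, 15). Steps 6–7 and 10–11 prepare the two side fragments.

**Step 9 (key step).**
What may go wrong: the ester is deactivated as a doubly vinylogous carbonate, so closure may be slow. Part of the material may remain in chain geometries that cannot bring C4a to C8a if isomerisation in the anion is incomplete. The enolate oxygen could close on chain C3 by addition–elimination, or the less acidic chain C8 could do so. Released methoxide could cleave the C4a–C4 bond.
Fallback, from 6 back to 13: compound 6 is converted with LiN(i-Pr)2 (3.3 equiv) into its trianion, which is acylated at the terminal methyl by 10 to give the unmasked triketo ester methyl 2-lavandulyl-8-(methoxymethoxy)-3,5,7-trioxooctanoate F1. Mg(OMe)2 in methanol should then bring about the Claisen fold within the magnesium chelate, giving 2-(methoxymethoxy)-1-(2,4,6-trihydroxy-3-lavandulylphenyl)ethanone F2. The aldol fold through C8 cannot aromatise because C8 is substituted. Treatment with MOMCl (2.1 equiv) and i-Pr2NEt should cap the para hydroxyl and the less hindered ortho hydroxyl, leaving free the chelated hydroxyl beside the side chain, which is 13. The cost is that the O8a/O5 distinction then depends on a selective protection and is no longer built in, and that an aldol closure from chain C8 onto the chain C3 ketone has to be held back by the chelate.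

**Step 5.**
What may go wrong: C-alkylation at chain C4 may compete with O-alkylation, or the second etherification may stop short, so the bis(enol ether) is formed inefficiently.
Fallback, from 5 back to 7: the enol ethers are installed one at a time around the chain extension. Compound 5 is O-alkylated (NaH, MOMCl, THF–DMPU) to methyl 2-lavandulyl-3-(methoxymethoxy)but-2-enoate F3. Its γ-methyl is deprotonated with LiN(i-Pr)2 and acylated with N-methoxy-N-methylacetamide to methyl 2-lavandulyl-3-(methoxymethoxy)-5-oxohex-2-enoate F4. The doubly activated chain C4 methylene of F4 is then deprotonated (NaH) and O-alkylated with MOMCl to give 7.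

**Step 8.**
What may go wrong: proton transfer between the trienolate and the amide may return starting material, or bond formation may occur through an internal carbon of the trienolate and not the terminal one.
Fallback, from 7 and 9 back to 11: ester 9 is reduced with i-Bu2AlH at −78 °C to 2-(methoxymethoxy)acetaldehyde F5. The trienolate of 7 is added to it to give methyl 7-hydroxy-2-lavandulyl-3,5,8-tris(methoxymethoxy)octa-2,4-dienoate F6, and Dess–Martin oxidation gives 11. The aldehyde is a faster electrophile than the amide, and aldol addition is reversible, so adducts at hindered internal carbons can revert and drain to the terminal adduct.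

**Step 12.**
What may go wrong: acylation of the doubly flanked, hydrogen-bonded phenol may be slower than rearrangement of the activated acid to an unreactive N-acylurea.
Fallback, from 13 and 16 back to 18, bypassing 17: acid 16 is converted with 1,1'-carbonyldiimidazole into [2,4-bis(methoxymethoxy)phenyl](imidazol-1-yl)methanone F7. Ketone 13 is converted with LiN(SiMe3)2 (3.3 equiv) into its phenoxide–enolate dianion, which is C-aroylated by F7 at the enolate carbon to give 18 directly. The hindered oxygen is thus never acylated.

**Step 15.**
What may go wrong: protonation of the isopropenyl group may compete with acetal cleavage, leading to ether ring closure by the C7 oxygen or to double-bond migration that erodes the stereocentre.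
Fallback, from 19 back to 20: the acetals are cleaved without a strong protic acid, using ZnBr2 and propane-1-thiol in CH2Cl2 at 0 °C. The Lewis acid activates each acetal and the thiol takes up the methoxymethyl group, which changes the mechanism from solvolysis to soft-nucleophile transfer. This fallback makes no compound outside the list and is entered as F0.

## Further compounds

F1 | step 9 | methyl 8-(methoxymethoxy)-2-[(2S)-5-methyl-2-(prop-1-en-2-yl)hex-4-en-1-yl]-3,5,7-trioxooctanoate | C=C(C)[C@@H](CC=C(C)C)CC(C(=O)OC)C(=O)CC(=O)CC(=O)COCOC
F2 | step 9 | 2-(methoxymethoxy)-1-{2,4,6-trihydroxy-3-[(2S)-5-methyl-2-(prop-1-en-2-yl)hex-4-en-1-yl]phenyl}ethan-1-one | C=C(C)[C@@H](CC=C(C)C)Cc1c(O)cc(O)c(C(=O)COCOC)c1O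
F3 | step 5 | methyl 3-(methoxymethoxy)-2-[(2S)-5-methyl-2-(prop-1-en-2-yl)hex-4-en-1-yl]but-2-enoate | C=C(C)[C@@H](CC=C(C)C)CC(C(=O)OC)=C(C)OCOC
F4 | step 5 | methyl 3-(methoxymethoxy)-2-[(2S)-5-methyl-2-(prop-1-en-2-yl)hex-4-en-1-yl]-5-oxohex-2-enoate | C=C(C)[C@@H](CC=C(C)C)CC(C(=O)OC)=C(OCOC)CC(C)=O
F5 | step 8 | 2-(methoxymethoxy)acetaldehyde | COCOCC=O
F6 | step 8 | methyl 7-hydroxy-3,5,8-tris(methoxymethoxy)-2-[(2S)-5-methyl-2-(prop-1-en-2-yl)hex-4-en-1-yl]octa-2,4-dienoate | C=C(C)[C@@H](CC=C(C)C)CC(C(=O)OC)=C(OCOC)C=C(OCOC)CC(O)COCOC
F7 | step 12 | [2,4-bis(methoxymethoxy)phenyl](1H-imidazol-1-yl)methanone | COCOc1ccc(C(=O)n2ccnc2)c(OCOC)c1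
F0 | step 15 | none | none
A1 | alternative 1 | 1-[3-lavandulyl-6-methoxy-2,4-bis(methoxymethoxy)phenyl]-2-(methoxymethoxy)-3-[2,4-bis(triisopropylsiloxy)phenyl]propane-1,3-dione | C=C(C)[C@@H](CC=C(C)C)Cc1c(OCOC)cc(OC)c(C(=O)C(OCOC)C(=O)c2ccc(O[Si](C(C)C)(C(C)C)C(C)C)cc2O[Si](C(C)C)(C(C)C)C(C)C)c1OCOC
A2 | alternative 1 | 2-iodo-4-lavandulyl-1-methoxy-3,5-bis(methoxymethoxy)benzene | C=C(C)[C@@H](CC=C(C)C)Cc1c(OCOC)cc(OC)c(I)c1OCOC
A3 | alternative 1 | 2-(methoxymethoxy)-1-[2,4-bis(triisopropylsiloxy)phenyl]ethanone | COCOCC(=O)c1ccc(O[Si](C(C)C)(C(C)C)C(C)C)cc1O[Si](C(C)C)(C(C)C)C(C)C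
A4 | alternative 1 | carbon monoxide | [C-]#[O+]
A5 | alternative 2 | 5-hydroxy-8-lavandulyl-3-(methoxymethoxy)-2-[2,4-bis(methoxymethoxy)phenyl]-7-(triisopropylsiloxy)-4H-chromen-4-one | C=C(C)[C@@H](CC=C(C)C)Cc1c(O[Si](C(C)C)(C(C)C)C(C)C)cc(O)c2c(=O)c(OCOC)c(-c3ccc(OCOC)cc3OCOC)oc12
A6 | alternative 2 | 2-[2,4-bis(methoxymethoxy)phenyl]-6-[(4S)-2-diazo-7-methyl-4-(prop-1-en-2-yl)oct-6-enoyl]-3-(methoxymethoxy)-4H-pyran-4-one | C=C(C)[C@@H](CC=C(C)C)CC(=[N+]=[N-])C(=O)c1cc(=O)c(OCOC)c(-c2ccc(OCOC)cc2OCOC)o1
A7 | alternative 2 | (4S)-2-{6-[2,4-bis(methoxymethoxy)phenyl]-5-(methoxymethoxy)-4-oxo-4H-pyran-2-yl}-7-methyl-4-(prop-1-en-2-yl)octa-1,6-dien-1-one | C=C(C)[C@@H](CC=C(C)C)CC(=C=O)c1cc(=O)c(OCOC)c(-c2ccc(OCOC)cc2OCOC)o1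
A8 | alternative 2 | (triisopropylsiloxy)ethyne | C#CO[Si](C(C)C)(C(C)C)C(C)C
A9 | alternative 3 | 8-lavandulyl-3,5,7-tris(methoxymethoxy)-2-[2,4-bis(methoxymethoxy)phenyl]-4H-chromen-4-one | C=C(C)[C@@H](CC=C(C)C)Cc1c(OCOC)cc(OCOC)c2c(=O)c(OCOC)c(-c3ccc(OCOC)cc3OCOC)oc12
A10 | alternative 3 | 2-lavandulyl-3,5-bis(methoxymethoxy)-6-(trimethylsilyl)phenyl trifluoromethanesulfonate | C=C(C)[C@@H](CC=C(C)C)Cc1c(OCOC)cc(OCOC)c([Si](C)(C)C)c1OS(=O)(=O)C(F)(F)F
A11 | alternative 3 | 3-lavandulyl-4,6-bis(methoxymethoxy)-1,2-didehydrobenzene | C=C(C)[C@@H](CC=C(C)C)CC1=C(OCOC)C=C(OCOC)C#C1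
A12 | alternative 3 | methyl 2-(methoxymethoxy)-3-[2,4-bis(methoxymethoxy)phenyl]-3-oxopropanoate | COCOC(C(=O)OC)C(=O)c1ccc(OCOC)cc1OCOC
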